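The C4–carbinol bond is made by a lactone-enolate aldol addition. Oxolane C4 lies next to the ring methylene C5; carried as a lactone carbonyl, C5 turns C4 into an enolate carbon, and the oxolane ring O1–C2–C3–C4–C5 is then a trans-4,5-disubstituted γ-butyrolactone. Its zinc enolate adds reversibly to silyl-protected vanillin: one operation joins the two halves and sets both C4 (trans to the C3 arm) and the carbinol centre (anti), the all-trans, chelated aldolate being the thermodynamic sink. The lactone comes from an Evans syn-aldol/lactonisation of a succinate imide; afterwards C5 is reduced and the ring re-closed by etherification.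

Key step: step 6

Remark on the chemistry: the target has the oxolane substituents 2,3-trans and 3,4-trans (2S,3R,4S), and the (S)-carbinol is anti to C3 when the chain C5–C4–carbinol–aryl is drawn extended. Vanillin, (S)-4-benzyl-1,3-oxazolidin-2-one and methyl 4-chloro-4-oxobutanoate are taken as commercial.

Step 1
Reactants: 1 vanillin
Product: 2 3-methoxy-4-[(triisopropylsilyl)oxy]benzaldehyde
Conditions: TIPSCl, imidazole, DMF, rt
Reagents that add atoms: chlorotriisopropylsilane (TIPSCl), CC(C)[Si](Cl)(C(C)C)C(C)C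
Why: Phenol silylation; the bulky aryl silyl ether should survive the later enolate, hydride and sulfonylation steps and leave with fluoride at the end.

Step 2
Reactants: 3 (S)-4-benzyl-1,3-oxazolidin-2-one; 4 methyl 4-chloro-4-oxobutanoate
Product: 6 methyl 4-[(4S)-4-benzyl-2-oxo-1,3-oxazolidin-3-yl]-4-oxobutanoate, via N-lithio oxazolidinone 5 (not isolated)
Conditions: n-BuLi, THF, −78 °C; then 4, −78 to 0 °C
Reagents that add atoms: none
Why: N-acylation of the lithiated Evans oxazolidinone by the acid chloride is far faster than attack on the methyl ester and leaves the auxiliary stereocentre untouched.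

Step 3
Reactants: 6 methyl 4-[(4S)-4-benzyl-2-oxo-1,3-oxazolidin-3-yl]-4-oxobutanoate; 2 3-methoxy-4-[(triisopropylsilyl)oxy]benzaldehyde
Product: 9 (4S)-4-benzyl-3-{[(2S,3S)-2-{3-methoxy-4-[(triisopropylsilyl)oxy]phenyl}-5-oxooxolan-3-yl]carbonyl}-1,3-oxazolidin-2-one, via dibutylboron Z-enolate 7 (not isolated), via syn-aldol adduct 8 (not isolated)
Conditions: Bu2BOTf, i-Pr2NEt, CH2Cl2, −78 to 0 °C; 2, −78 to 0 °C; H2O2, pH 7 buffer, MeOH, 0 °C; then PPTS (cat.), CH2Cl2, rt
Reagents that add atoms: none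
Why: Evans syn-aldol followed by lactonisation: the imide-side Z-boron enolate adds through a chair transition state on the face away from the benzyl group, which sets the aryl carbinol carbon (future oxolane C2, S) and its neighbour (future C3), and the syn γ-hydroxy ester then closes to the trans γ-lactone with loss of methanol.

Step 4
Reactants: 9 (4S)-4-benzyl-3-{[(2S,3S)-2-{3-methoxy-4-[(triisopropylsilyl)oxy]phenyl}-5-oxooxolan-3-yl]carbonyl}-1,3-oxazolidin-2-one
Product: 10 (4R,5S)-4-(hydroxymethyl)-5-{3-methoxy-4-[(triisopropylsilyl)oxy]phenyl}oxolan-2-one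
Conditions: NaBH4, THF/H2O (4:1), 0 °C to rt
Reagents that add atoms: none
Why: Reductive cleavage of an N-acyl oxazolidinone with NaBH4 in wet THF should be much faster than reduction of the γ-lactone, so the auxiliary is released and the future C3 hydroxymethyl group is formed without touching a stereocentre.

Step 5
Reactants: 10 (4R,5S)-4-(hydroxymethyl)-5-{3-methoxy-4-[(triisopropylsilyl)oxy]phenyl}oxolan-2-one
Product: 11 (4R,5S)-4-{[(tert-butyldimethylsilyl)oxy]methyl}-5-{3-methoxy-4-[(triisopropylsilyl)oxy]phenyl}oxolan-2-one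
Conditions: TBSCl, imidazole, DMF, rt
Reagents that add atoms: tert-butyldimethylsilyl chloride (TBSCl), CC(C)(C)[Si](C)(C)Cl
Why: Silylation of the primary alcohol; it blocks lactone migration to this oxygen and marks it as the CH2O group that must not take part in the later ring closure.

Step 6
Reactants: 11 (4R,5S)-4-{[(tert-butyldimethylsilyl)oxy]methyl}-5-{3-methoxy-4-[(triisopropylsilyl)oxy]phenyl}oxolan-2-one; 2 3-methoxy-4-[(triisopropylsilyl)oxy]benzaldehyde
Product: 14 (3R,4R,5S)-4-{[(tert-butyldimethylsilyl)oxy]methyl}-3-[(S)-hydroxy{3-methoxy-4-[(triisopropylsilyl)oxy]phenyl}methyl]-5-{3-methoxy-4-[(triisopropylsilyl)oxy]phenyl}oxolan-2-one, via lithium enolate 12 (not isolated), via chlorozinc enolate 13 (not isolated)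
Conditions: LiN(SiMe3)2, THF, −78 °C; ZnCl2, −78 °C; 2, −78 to −20 °C; aq. NH4Cl
Reagents that add atoms: none
Why: LiN(SiMe3)2 removes a proton from the only acidic CH2 of 11 (next to the lactone carbonyl, the future oxolane C5) to give the ring-locked E-enolate 12, ZnCl2 turns it into the zinc enolate 13, and this adds to the aldehyde carbon of 2 through a six-membered chair transition state. The closest known reaction type is the anti-selective aldol addition of zinc enolates of cyclic esters and ketones to aromatic aldehydes under equilibrating conditions. No ring is closed. The new ring stereocentre (future oxolane C4) is set by the adjacent carbon bearing the CH2OTBS arm, the aldehyde entering on the opposite face (3,4-trans), and the new carbinol centre is set by the fixed enolate geometry, which in the chair with the aryl group equatorial gives the anti, (S)-configured alcohol. Because aldolates of aromatic aldehydes revert easily, syn and anti zinc aldolates can interconvert by retro-aldol/aldol, and the chelate with the aryl group equatorial on the all-trans lactone should be the sink, so kinetic and thermodynamic preference coincide. The step needs trans over cis attack and anti over syn addition; the arm on lactone C4 secures the first, the locked E-enolate together with the chelating zinc counter-ion the second.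

Step 7
Reactants: 14 (3R,4R,5S)-4-{[(tert-butyldimethylsilyl)oxy]methyl}-3-[(S)-hydroxy{3-methoxy-4-[(triisopropylsilyl)oxy]phenyl}methyl]-5-{3-methoxy-4-[(triisopropylsilyl)oxy]phenyl}oxolan-2-one
Product: 15 (1S,2R,3S,4S)-2-{[(tert-butyldimethylsilyl)oxy]methyl}-3-(hydroxymethyl)-1,4-bis{3-methoxy-4-[(triisopropylsilyl)oxy]phenyl}butane-1,4-diol
Conditions: LiAlH4, THF, −10 to 0 °C
Reagents that add atoms: none
Why: Hydride reduction of the lactone to the 1,4-diol brings C5 to the CH2 level without touching silyl ethers or stereocentres, and the low temperature should suppress retro-aldol of the β-hydroxy lactone.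

Step 8
Reactants: 15 (1S,2R,3S,4S)-2-{[(tert-butyldimethylsilyl)oxy]methyl}-3-(hydroxymethyl)-1,4-bis{3-methoxy-4-[(triisopropylsilyl)oxy]phenyl}butane-1,4-diol
Product: 17 (S)-[(3S,4R,5S)-4-{[(tert-butyldimethylsilyl)oxy]methyl}-5-{3-methoxy-4-[(triisopropylsilyl)oxy]phenyl}oxolan-3-yl]{3-methoxy-4-[(triisopropylsilyl)oxy]phenyl}methanol, via primary tosylate 16 (not isolated)
Conditions: TsCl, pyridine, CH2Cl2, 0 °C to rt, then 40 °C
Reagents that add atoms: none
Why: Selective sulfonylation of the only primary hydroxyl followed by intramolecular Williamson etherification (5-exo-tet) by the benzylic hydroxyl four atoms away closes the oxolane with retention at the benzylic carbon, whereas the other carbinol could only form a strained oxetane.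

Step 9
Reactants: 17 (S)-[(3S,4R,5S)-4-{[(tert-butyldimethylsilyl)oxy]methyl}-5-{3-methoxy-4-[(triisopropylsilyl)oxy]phenyl}oxolan-3-yl]{3-methoxy-4-[(triisopropylsilyl)oxy]phenyl}methanol
Product: 18 4-[(2S,3R,4S)-4-[(S)-hydroxy(4-hydroxy-3-methoxyphenyl)methyl]-3-(hydroxymethyl)oxolan-2-yl]-2-methoxyphenol
Conditions: Bu4NF, AcOH, THF, 0 °C to rt
Reagents that add atoms: none
Why: Fluoride-mediated cleavage of the two aryl and one alkyl silyl ethers in one operation, with AcOH buffering to keep the freed p-hydroxybenzylic alcohol from base-induced quinone methide formation.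

Compound list
1 | vanillin (4-hydroxy-3-methoxybenzaldehyde) | COc1cc(C=O)ccc1O | starting material
2 | 3-methoxy-4-[(triisopropylsilyl)oxy]benzaldehyde | COc1cc(C=O)ccc1O[Si](C(C)C)(C(C)C)C(C)C | intermediate
3 | (S)-4-benzyl-1,3-oxazolidin-2-one | O=C1N[C@@H](Cc2ccccc2)CO1 | starting material
4 | methyl 4-chloro-4-oxobutanoate | COC(=O)CCC(=O)Cl | starting material
5 | N-lithio derivative of 3 (not isolated) | [Li]N1C(=O)OC[C@@H]1Cc1ccccc1 | intermediate
6 | methyl 4-[(4S)-4-benzyl-2-oxo-1,3-oxazolidin-3-yl]-4-oxobutanoate | COC(=O)CCC(=O)N1C(=O)OC[C@@H]1Cc1ccccc1 | intermediate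
7 | dibutylboron Z-enolate of 6 (not isolated) | CCCCB(CCCC)O/C(=C\CC(=O)OC)N1C(=O)OC[C@@H]1Cc1ccccc1 | intermediate
8 | methyl (3S,4S)-3-{[(4S)-4-benzyl-2-oxo-1,3-oxazolidin-3-yl]carbonyl}-4-hydroxy-4-{3-methoxy-4-[(triisopropylsilyl)oxy]phenyl}butanoate (syn-aldol adduct, not isolated) | COC(=O)C[C@H](C(=O)N1C(=O)OC[C@@H]1Cc1ccccc1)[C@H](O)c1ccc(O[Si](C(C)C)(C(C)C)C(C)C)c(OC)c1 | intermediate
9 | (4S)-4-benzyl-3-{[(2S,3S)-2-{3-methoxy-4-[(triisopropylsilyl)oxy]phenyl}-5-oxooxolan-3-yl]carbonyl}-1,3-oxazolidin-2-one | O=C1O[C@H](c2ccc(O[Si](C(C)C)(C(C)C)C(C)C)c(OC)c2)[C@@H](C(=O)N2C(=O)OC[C@@H]2Cc2ccccc2)C1 | intermediate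
10 | (4R,5S)-4-(hydroxymethyl)-5-{3-methoxy-4-[(triisopropylsilyl)oxy]phenyl}oxolan-2-one | O=C1O[C@H](c2ccc(O[Si](C(C)C)(C(C)C)C(C)C)c(OC)c2)[C@@H](CO)C1 | intermediate
11 | (4R,5S)-4-{[(tert-butyldimethylsilyl)oxy]methyl}-5-{3-methoxy-4-[(triisopropylsilyl)oxy]phenyl}oxolan-2-one | O=C1O[C@H](c2ccc(O[Si](C(C)C)(C(C)C)C(C)C)c(OC)c2)[C@@H](CO[Si](C)(C)C(C)(C)C)C1 | intermediate
12 | lithium enolate of 11 (not isolated) | [Li]OC1=C[C@H](CO[Si](C)(C)C(C)(C)C)[C@@H](c2ccc(O[Si](C(C)C)(C(C)C)C(C)C)c(OC)c2)O1 | intermediate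
13 | chlorozinc enolate of 11 (not isolated) | Cl[Zn]OC1=C[C@H](CO[Si](C)(C)C(C)(C)C)[C@@H](c2ccc(O[Si](C(C)C)(C(C)C)C(C)C)c(OC)c2)O1 | intermediate
14 | (3R,4R,5S)-4-{[(tert-butyldimethylsilyl)oxy]methyl}-3-[(S)-hydroxy{3-methoxy-4-[(triisopropylsilyl)oxy]phenyl}methyl]-5-{3-methoxy-4-[(triisopropylsilyl)oxy]phenyl}oxolan-2-one | COc1cc([C@@H](O)[C@@H]2C(=O)O[C@H](c3ccc(O[Si](C(C)C)(C(C)C)C(C)C)c(OC)c3)[C@H]2CO[Si](C)(C)C(C)(C)C)ccc1O[Si](C(C)C)(C(C)C)C(C)C | intermediate
15 | (1S,2R,3S,4S)-2-{[(tert-butyldimethylsilyl)oxy]methyl}-3-(hydroxymethyl)-1,4-bis{3-methoxy-4-[(triisopropylsilyl)oxy]phenyl}butane-1,4-diol | COc1cc([C@@H](O)[C@H](CO)[C@H](CO[Si](C)(C)C(C)(C)C)[C@H](O)c2ccc(O[Si](C(C)C)(C(C)C)C(C)C)c(OC)c2)ccc1O[Si](C(C)C)(C(C)C)C(C)C | intermediate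
16 | primary mono-tosylate of 15 (not isolated) | COc1cc([C@@H](O)[C@H](COS(=O)(=O)c2ccc(C)cc2)[C@H](CO[Si](C)(C)C(C)(C)C)[C@H](O)c2ccc(O[Si](C(C)C)(C(C)C)C(C)C)c(OC)c2)ccc1O[Si](C(C)C)(C(C)C)C(C)C | intermediate
17 | (S)-[(3S,4R,5S)-4-{[(tert-butyldimethylsilyl)oxy]methyl}-5-{3-methoxy-4-[(triisopropylsilyl)oxy]phenyl}oxolan-3-yl]{3-methoxy-4-[(triisopropylsilyl)oxy]phenyl}methanol | COc1cc([C@@H](O)[C@@H]2CO[C@H](c3ccc(O[Si](C(C)C)(C(C)C)C(C)C)c(OC)c3)[C@H]2CO[Si](C)(C)C(C)(C)C)ccc1O[Si](C(C)C)(C(C)C)C(C)C | intermediate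
18 | 4-[(2S,3R,4S)-4-[(S)-hydroxy(4-hydroxy-3-methoxyphenyl)methyl]-3-(hydroxymethyl)oxolan-2-yl]-2-methoxyphenol | COc1cc([C@@H](O)[C@@H]2CO[C@H](c3ccc(O)c(OC)c3)[C@H]2CO)ccc1O | target

Total step count: 9. Longest linear sequence: 8 steps (steps 2 to 9, from 3 and 4 to 18).

Steps most likely to fail

1. Step 6 – erosion of the carbinol configuration, through incomplete funnelling between the syn and anti aldolates or retro-aldol on work-up. The fallback sets out from 11 and 2 and comes back at 14. The aldol is run under purely kinetic lithium conditions without ZnCl2, which should give 14 mixed with its carbinol epimer F1. Oxidation of the mixture with Dess–Martin periodinane removes the carbinol centre and should give the single β-keto lactone F2, whose ring carbon between the two carbonyls settles trans to the neighbouring arm. Reagent-controlled reduction of the aryl ketone with (R)-2-methyl-CBS-oxazaborolidine and catecholborane, the aryl group acting as the large substituent, should then deliver 14.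

2. Step 8 – loss of chemoselectivity in the sulfonylation, by attack at or ionisation of the two electron-rich benzylic carbinols. The fallback sets out from 14 and comes back at 18. The carbinol is capped first (TBSOTf, 2,6-lutidine) to the bis-TBS lactone F3, and LiAlH4 then gives the 1,4-diol F4, which has only one secondary hydroxyl. A Mitsunobu cyclodehydration (PPh3, DIAD) should close the ring with retention at the benzylic carbon to the fully silylated oxolane F5, and the fluoride treatment of step 9 (Bu4NF, AcOH) releases 18.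

3. Step 4 – over-reduction or acyl migration, by hydride attack on the lactone or shift of the lactone to the new primary alkoxide. The fallback sets out from 9 and comes back at 10. LiOH/H2O2 at 0 °C cleaves the imide to the lactone carboxylic acid F6, and BH3·SMe2 reduces the acid in the presence of the lactone.

Further compounds
F1 | step 6 | (3R,4R,5S)-4-{[(tert-butyldimethylsilyl)oxy]methyl}-3-[(R)-hydroxy{3-methoxy-4-[(triisopropylsilyl)oxy]phenyl}methyl]-5-{3-methoxy-4-[(triisopropylsilyl)oxy]phenyl}oxolan-2-one (carbinol epimer of 14) | COc1cc([C@H](O)[C@@H]2C(=O)O[C@H](c3ccc(O[Si](C(C)C)(C(C)C)C(C)C)c(OC)c3)[C@H]2CO[Si](C)(C)C(C)(C)C)ccc1O[Si](C(C)C)(C(C)C)C(C)C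
F2 | step 6 | (3R,4R,5S)-4-{[(tert-butyldimethylsilyl)oxy]methyl}-3-{3-methoxy-4-[(triisopropylsilyl)oxy]benzoyl}-5-{3-methoxy-4-[(triisopropylsilyl)oxy]phenyl}oxolan-2-one | COc1cc(C(=O)[C@@H]2C(=O)O[C@H](c3ccc(O[Si](C(C)C)(C(C)C)C(C)C)c(OC)c3)[C@H]2CO[Si](C)(C)C(C)(C)C)ccc1O[Si](C(C)C)(C(C)C)C(C)C
F3 | step 8 | (3R,4R,5S)-3-[(S)-[(tert-butyldimethylsilyl)oxy]{3-methoxy-4-[(triisopropylsilyl)oxy]phenyl}methyl]-4-{[(tert-butyldimethylsilyl)oxy]methyl}-5-{3-methoxy-4-[(triisopropylsilyl)oxy]phenyl}oxolan-2-one | COc1cc([C@@H](O[Si](C)(C)C(C)(C)C)[C@@H]2C(=O)O[C@H](c3ccc(O[Si](C(C)C)(C(C)C)C(C)C)c(OC)c3)[C@H]2CO[Si](C)(C)C(C)(C)C)ccc1O[Si](C(C)C)(C(C)C)C(C)C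
F4 | step 8 | (1S,2R,3S,4S)-4-[(tert-butyldimethylsilyl)oxy]-2-{[(tert-butyldimethylsilyl)oxy]methyl}-3-(hydroxymethyl)-1,4-bis{3-methoxy-4-[(triisopropylsilyl)oxy]phenyl}butan-1-ol | COc1cc([C@@H](O[Si](C)(C)C(C)(C)C)[C@H](CO)[C@H](CO[Si](C)(C)C(C)(C)C)[C@H](O)c2ccc(O[Si](C(C)C)(C(C)C)C(C)C)c(OC)c2)ccc1O[Si](C(C)C)(C(C)C)C(C)C
F5 | step 8 | (2S,3R,4S)-4-[(S)-[(tert-butyldimethylsilyl)oxy]{3-methoxy-4-[(triisopropylsilyl)oxy]phenyl}methyl]-3-{[(tert-butyldimethylsilyl)oxy]methyl}-2-{3-methoxy-4-[(triisopropylsilyl)oxy]phenyl}oxolane | COc1cc([C@@H](O[Si](C)(C)C(C)(C)C)[C@@H]2CO[C@H](c3ccc(O[Si](C(C)C)(C(C)C)C(C)C)c(OC)c3)[C@H]2CO[Si](C)(C)C(C)(C)C)ccc1O[Si](C(C)C)(C(C)C)C(C)C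
F6 | step 4 | (2S,3S)-2-{3-methoxy-4-[(triisopropylsilyl)oxy]phenyl}-5-oxooxolane-3-carboxylic acid | O=C1O[C@H](c2ccc(O[Si](C(C)C)(C(C)C)C(C)C)c(OC)c2)[C@@H](C(=O)O)C1
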